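## Retrosynthetic overview

1. The 5α-hydroperoxide and the 4(15)-methylene come last, by photooxygenation of the tetrasubstituted C4=C5 alkene of the fully dressed eudesm-4-ene.
2. The cis 8β-acetoxy/7β-acrylate pair comes from a C8 ketone. The C7–C11 bond is made with methyl 3-nitroacrylate, which acts as an acrylate α-cation equivalent, and the ketone is then reduced from the α face and acetylated.
3. The 3α-angelate comes from the 3β-allylic alcohol by inversion with angelic acid.
4. Key disconnection: ring B is a ring-expanded cyclopentanone. One carbon from CH2Br2 becomes C9, and quaternary C10 shifts 1,2 from C8 to C9, which moves the carbonyl to C8.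
5. Ring order: the five-membered ring is bought, ring A is annulated onto it with ethyl vinyl ketone (this sets C10), and the five-membered ring is then expanded to ring B.

Assumption: the SMILES is read as (3R,5S,7R,8R,10R), that is 3α-angeloyloxy, 5α-OOH, 7β side chain, 8β-OAc and 10β-methyl. Eudesmane numbering is used throughout (ring A = C1–C5, C10; ring B = C5–C10; C14 on C10; C15 on C4; C11–C13 on C7).

## Route

Step 1
Reactants: 1 2-methylcyclopentane-1,3-dione; 2 pent-1-en-3-one (ethyl vinyl ketone)
Product: 4 (7aS)-4,7a-dimethyl-2,3,7,7a-tetrahydro-1H-indene-1,5(6H)-dione, via prochiral triketone 3 (not isolated)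
Conditions: 2 (1.3 equiv), Et3N (5 mol %), MeCN, rt; then L-phenylalanine (1.0 equiv), (1S)-(+)-camphor-10-sulfonic acid (0.5 equiv), 70 °C; recrystallise to raise ee
Reagents that add atoms: none
Why: Michael addition followed by the amino-acid-mediated Hajos–Parrish–Eder–Sauer–Wiechert aldol condensation (Robinson annulation), in which the L-phenylalanine enamine of the side-chain ketone attacks only one of the two enantiotopic ring carbonyls, setting C10 as S (the 10β-methyl series), and dehydration closes ring A as the tetrasubstituted enone.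

Step 2
Reactants: 4 (7aS)-4,7a-dimethyl-2,3,7,7a-tetrahydro-1H-indene-1,5(6H)-dione; 5 dibromomethane
Product: 9 (6S,8aR)-6-hydroxy-5,8a-dimethyl-3,4,6,7,8,8a-hexahydronaphthalen-2(1H)-one, via lithium dibromomethyl carbinolate 6 (not isolated), via magnesium carbenoid 7 (not isolated), via chloromagnesium enolate 8 (not isolated)
Conditions: 5 (1.3 equiv), LiN(i-Pr)2 (1.25 equiv, added last), THF, −90 °C; i-PrMgCl·LiCl (1.4 equiv), −78 to 0 °C; i-Bu2AlH (2 equiv), −78 °C; EtOAc, then aq. potassium sodium tartrate
Reagents that add atoms: none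
Why: Proposed new method: this is a one-flask homologation–reduction in which LiCHBr2 adds from the α face to the more electrophilic, non-conjugated C8 carbonyl; Br/Mg exchange with i-PrMgCl·LiCl, which is too mild to touch the tetrasubstituted enone (unlike the alkyllithium of the classical protocol), then gives a magnesium β-oxido carbenoid; the oxido group pushes the electron-richer, more substituted C8–C10 σ bond into the C–Br σ* orbital, so quaternary C10 shifts from C8 to the new C9 with retention, ring B grows from five to six atoms and the carbonyl ends at C8; the resulting enolate masks that new ketone while i-Bu2AlH delivers hydride axially to the α face of the C3 enone carbonyl, giving 3β-OH (S); the closest known reaction type is the lithium β-oxido carbenoid ring enlargement of 1-(dibromomethyl)cycloalkanols (a semipinacol-type 1,2-shift), which has not been shown as a magnesium variant from a gem-dibromide, on an unprotected enone, or coupled to an enolate-masked reduction.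

Step 3
Reactants: 9 (6S,8aR)-6-hydroxy-5,8a-dimethyl-3,4,6,7,8,8a-hexahydronaphthalen-2(1H)-one; 10 angelic acid
Product: 11 (3R,10R)-3α-angeloyloxy-11,12,13-trinoreudesm-4-en-8-one
Conditions: 10 (1.5 equiv), PPh3, DIAD, toluene, −20 to 0 °C
Reagents that add atoms: none
Why: Mitsunobu esterification, in which angelate displaces the activated pseudo-equatorial 3β-oxyphosphonium group by SN2 from the open α face and inverts C3 to the 3α (R) ester; SN2' attack is blocked at fully substituted C5, and the cold neutral medium keeps the Z geometry and leaves the ketone alone.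

Step 4
Reactants: 12 methyl acrylate
Product: 14 methyl (E)-3-nitroacrylate, via methyl 2-iodo-3-nitropropanoate 13 (not isolated)
Conditions: AgNO2, I2, Et2O, 0 °C to rt; then Et3N, 0 °C
Reagents that add atoms: AgNO2 (silver nitrite), [Ag+].[O-]N=O
Why: Radical nitryl iodide addition (NO2 to the terminal carbon, iodine α to the ester) followed by E1cB dehydroiodination gives the E nitroalkene, and no stereocentre is formed.

Step 5
Reactants: 11 (3R,10R)-3α-angeloyloxy-11,12,13-trinoreudesm-4-en-8-one; 14 methyl (E)-3-nitroacrylate
Product: 17 methyl (3R,7R,10R)-3α-angeloyloxy-8-oxoeudesma-4,11(13)-dien-12-oate, via lithium enolate 15 (not isolated), via nitro keto ester 16 (not isolated)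
Conditions: LiN(SiMe3)2 (1.05 equiv), THF, −78 °C; 14 (1.1 equiv), −78 °C; AcOH; then Et3N, CH2Cl2, 0 °C to rt, stopped as soon as the C7 epimers have converged
Reagents that add atoms: none
Why: Michael addition of the kinetic, less hindered C7 enolate (C9 is neopentyl) to the carbon β to the nitro group, which overrides the ester and so forms C7–C11 at the ester α-carbon, followed by E1cB loss of nitrous acid to unveil the acrylate; the doubly activated C7–H equilibrates under Et3N by axial α-face reprotonation, which puts the side chain equatorial (7β, R).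

Step 6
Reactants: 17 methyl (3R,7R,10R)-3α-angeloyloxy-8-oxoeudesma-4,11(13)-dien-12-oate
Product: 18 methyl (3R,7R,8R,10R)-3α-angeloyloxy-8β-hydroxyeudesma-4,11(13)-dien-12-oate
Conditions: NaBH4, CeCl3·7H2O, MeOH, −78 °C; pH 7 buffer; used at once
Reagents that add atoms: none
Why: Luche reduction, in which the 10β-methyl group blocks the axial β trajectory at C8, so hydride arrives from the α face and gives the axial 8β (R) alcohol cis to the side chain, while cold methanolic CeCl3 suppresses conjugate reduction of the acrylate and is too mild for lactonisation.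

Step 7
Reactants: 18 methyl (3R,7R,8R,10R)-3α-angeloyloxy-8β-hydroxyeudesma-4,11(13)-dien-12-oate
Product: 19 methyl (3R,7R,8R,10R)-8β-acetoxy-3α-angeloyloxyeudesma-4,11(13)-dien-12-oate
Conditions: Ac2O, DMAP (0.2 equiv), Et3N, CH2Cl2, 0 °C
Reagents that add atoms: acetic anhydride, CC(=O)OC(C)=O
Why: DMAP-catalysed acyl transfer (Steglich-type acetylation) outruns attack of the neutral axial hydroxyl on the conjugated ester, so the 8β-acetate forms with retention and no stereocentre changes.

Step 8
Reactants: 19 methyl (3R,7R,8R,10R)-8β-acetoxy-3α-angeloyloxyeudesma-4,11(13)-dien-12-oate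
Product: 20 methyl (3R,5S,7R,8R,10R)-8β-acetoxy-3α-angeloyloxy-5α-hydroperoxyeudesma-4(15),11(13)-dien-12-oate
Conditions: O2, tetraphenylporphyrin (0.5 mol %), white LED, CH2Cl2, −20 °C; no reductive work-up
Reagents that add atoms: dioxygen (as singlet oxygen), O=O
Why: Schenck ene reaction, in which singlet oxygen reacts only with the electron-rich tetrasubstituted C4=C5 bond (acrylate and angelate are electron-poor), approaches the α face anti to the 10β-methyl, bonds to C5 and takes a hydrogen from the freely rotating C15 methyl geminal to the bulky acyloxy-bearing C3 (H3 lies on the β face and is out of reach), setting 5α-OOH (S) and the 4(15)-methylene; the 4α-hydroperoxy-5-ene from abstraction at C6 is the expected minor isomer.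

## Compound list

1 | 2-methylcyclopentane-1,3-dione | CC1C(=O)CCC1=O | starting material
2 | pent-1-en-3-one (ethyl vinyl ketone) | C=CC(=O)CC | starting material
3 | 2-methyl-2-(3-oxopentyl)cyclopentane-1,3-dione | CCC(=O)CCC1(C)C(=O)CCC1=O | intermediate
4 | (7aS)-4,7a-dimethyl-2,3,7,7a-tetrahydro-1H-indene-1,5(6H)-dione | O=C1CC[C@]2(C)C(=O)CCC2=C1C | intermediate
5 | dibromomethane | BrCBr | starting material
6 | lithium (1S,7aS)-1-(dibromomethyl)-4,7a-dimethyl-5-oxo-2,3,5,6,7,7a-hexahydro-1H-inden-1-olate (CHBr2 on the α face, O on the β face) | O=C1CC[C@]2(C)[C@](O[Li])(C(Br)Br)CCC2=C1C | intermediate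
7 | bromo(chloromagnesio)methyl analogue of 6 (magnesium β-oxido carbenoid, carbenoid carbon not defined) | O=C1CC[C@]2(C)[C@](O[Li])(C(Br)[Mg]Cl)CCC2=C1C | intermediate
8 | chloromagnesium 8(9)-enolate of (10R)-11,12,13-trinoreudesm-4-ene-3,8-dione | O=C1CC[C@]2(C)C=C(O[Mg]Cl)CCC2=C1C | intermediate
9 | (6S,8aR)-6-hydroxy-5,8a-dimethyl-3,4,6,7,8,8a-hexahydronaphthalen-2(1H)-one (3β-hydroxy-11,12,13-trinoreudesm-4-en-8-one) | O=C1CCC2=C(C)[C@@H](O)CC[C@]2(C)C1 | intermediate
10 | angelic acid, (Z)-2-methylbut-2-enoic acid | C/C=C(/C)C(=O)O | starting material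
11 | (3R,10R)-3α-angeloyloxy-11,12,13-trinoreudesm-4-en-8-one | O=C1CCC2=C(C)[C@H](OC(=O)/C(C)=C\C)CC[C@]2(C)C1 | intermediate
12 | methyl acrylate | C=CC(=O)OC | starting material
13 | methyl 2-iodo-3-nitropropanoate (racemic) | COC(=O)C(I)C[N+](=O)[O-] | intermediate
14 | methyl (E)-3-nitroacrylate | COC(=O)/C=C/[N+](=O)[O-] | intermediate
15 | lithium 7(8)-enolate of 11 | [Li]OC1=CCC2=C(C)[C@H](OC(=O)/C(C)=C\C)CC[C@]2(C)C1 | intermediate
16 | methyl 3α-angeloyloxy-13-nitro-8-oxoeudesm-4-en-12-oate (mixture at C7 and C11) | COC(=O)C(C[N+](=O)[O-])C1CC2=C(C)[C@H](OC(=O)/C(C)=C\C)CC[C@]2(C)CC1=O | intermediate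
17 | methyl (3R,7R,10R)-3α-angeloyloxy-8-oxoeudesma-4,11(13)-dien-12-oate | C=C(C(=O)OC)[C@H]1CC2=C(C)[C@H](OC(=O)/C(C)=C\C)CC[C@]2(C)CC1=O | intermediate
18 | methyl (3R,7R,8R,10R)-3α-angeloyloxy-8β-hydroxyeudesma-4,11(13)-dien-12-oate | C=C(C(=O)OC)[C@H]1CC2=C(C)[C@H](OC(=O)/C(C)=C\C)CC[C@]2(C)C[C@H]1O | intermediate
19 | methyl (3R,7R,8R,10R)-8β-acetoxy-3α-angeloyloxyeudesma-4,11(13)-dien-12-oate | C=C(C(=O)OC)[C@H]1CC2=C(C)[C@H](OC(=O)/C(C)=C\C)CC[C@]2(C)C[C@H]1OC(C)=O | intermediate
20 | methyl (3R,5S,7R,8R,10R)-8β-acetoxy-3α-angeloyloxy-5α-hydroperoxyeudesma-4(15),11(13)-dien-12-oate (CNP0116769.2) | C=C(C(=O)OC)[C@H]1C[C@@]2(OO)C(=C)[C@H](OC(=O)/C(C)=C\C)CC[C@]2(C)C[C@H]1OC(C)=O | target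

## Step count and risks

Total step count: 8.
Longest linear sequence: 7 steps (1, 2, 3, 5, 6, 7, 8). Step 4 is a one-step side branch.

**Step 2 (the proposed new step).** There are three risks:
- LiCHBr2 may enolise 4 or touch the enone.
- The magnesium carbenoid may be sluggish.
- C7 may migrate instead of C10.

The fallback uses known chemistry. It sets out from 4 and comes back at 9. It replaces the carbenoid by a cationic thionium semipinacol, where migration of the more substituted carbon is the established outcome. Bis(methylthio)methyllithium (from CH2(SMe)2 and n-BuLi, THF, −78 °C) is added to the C8 carbonyl of 4. The enone is reduced in the same flask with i-Bu2AlH to give the 3β,8β-diol bearing an 8α-bis(methylthio)methyl group F1. The monovalent copper salt (CuOTf)2·C6H6 with i-Pr2NEt in benzene at 45 °C removes one methylthio group, and C10 shifts onto the thionium carbon to give the ring-expanded 9-methylthio-3β-hydroxy-8-ketone F2. SmI2 in THF–MeOH at −78 °C cleaves the α-carbon–sulfur bond and gives 9.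

**Step 5.** There are three risks:
- The hard lithium enolate may polymerise 14.
- Kinetic axial attack may leave the 7α epimer.
- The amine may carry 17 on to the conjugated 7(11)-ene.

The fallback sets out from 11 and comes back at 16. It changes the nucleophile to a neutral enamine. Compound 11 is condensed with pyrrolidine (4 Å sieves, toluene, rt, volatiles stripped) to give the 7(8)-pyrrolidine enamine F3. This adds to 14 in Et2O at −40 °C without any metal base. Hydrolysis in AcOH–NaOAc buffer gives 16 with C7 already under thermodynamic control. Only a short Et3N treatment is then needed to reach 17.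

**Step 6.** The risk is that the 8β-hydroxy ester 18 closes to the cis lactone before it can be acetylated. The fallback sets out from 17 and comes back at 19. It accepts the lactone instead of avoiding it. Compound 17 is reduced with NaBH4 in MeOH at 0 °C and left to cyclise to the 3α-angeloyloxyeudesma-4,11(13)-dien-8β,12-olide F4. LiOH (1.0 equiv) in THF–H2O at 0 °C opens the strained α-methylene lactone faster than the hindered angelate and gives the lithium 8β-hydroxy carboxylate F5. The dried salt is alkylated with MeI in DMF. Ac2O and DMAP are added to the same flask, so 18 is acetylated to 19 as it forms.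

## Further compounds

F1 | step 2 | (1S,5S,7aS)-1-[bis(methylthio)methyl]-4,7a-dimethyl-2,3,5,6,7,7a-hexahydro-1H-indene-1,5-diol (3β,8β-diol in eudesmane numbering) | O[C@H]1CC[C@]2(C)[C@](O)(C(SC)SC)CCC2=C1C
F2 | step 2 | 3β-hydroxy-9-methylthio-11,12,13-trinoreudesm-4-en-8-one (C9 not defined) | O[C@H]1CC[C@]2(C)C(SC)C(=O)CCC2=C1C
F3 | step 5 | 7(8)-pyrrolidine enamine of 11 | C1CCN(C1)C3=CCC2=C(C)[C@H](OC(=O)/C(C)=C\C)CC[C@]2(C)C3
F4 | step 6 | 3α-angeloyloxyeudesma-4,11(13)-dien-8β,12-olide | C=C3[C@H]1CC2=C(C)[C@H](OC(=O)/C(C)=C\C)CC[C@]2(C)C[C@H]1OC3=O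
F5 | step 6 | lithium 3α-angeloyloxy-8β-hydroxyeudesma-4,11(13)-dien-12-oate | [Li+].C=C(C(=O)[O-])[C@H]1CC2=C(C)[C@H](OC(=O)/C(C)=C\C)CC[C@]2(C)C[C@H]1O
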